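The route rests on cutting the C3–C4 bond of the furan ring, between the chain-bearing C3 and the adjacent unsubstituted C4–H. In one operation, ruthenium-catalysed ring-closing metathesis joins the CH2= group of a 2-substituted allyl ether to the vinyl group of an acrolein-derived mixed methyl acetal, and weak acid then expels methanol. The sensitive furan therefore appears only in the final flask. The precursor is the complete acetoxy hydroxy lactone chain ending in CH2=C(R)CH2O–CH(OMe)CH=CH2. It is assembled from a west aldehyde that already carries the acetal, so that the hindered secondary hydroxyl never competes in acetal exchange, and an east iodoalkene lactone.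

Key step: step 20

Remark on the chemistry: the acetal carbon is not controlled, so 11–13 and 26–31 are carried as mixtures of both configurations at that carbon (26 also at C6); the centre becomes sp2 in step 20.

Step 1
Reactants: 1 but-3-yn-1-ol
Product: 2 tert-butyl(but-3-yn-1-yloxy)diphenylsilane
Conditions: t-BuPh2SiCl, imidazole, CH2Cl2, 0 °C to rt
Reagents that add atoms: tert-butyl(chloro)diphenylsilane, CC(C)(C)[Si](Cl)(c1ccccc1)c1ccccc1
Why: Imidazole-promoted silylation masks the hydroxyl as a silyl ether that should survive the organoaluminium, organolithium and weak-acid steps ahead.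

Step 2
Reactants: 2 tert-butyl(but-3-yn-1-yloxy)diphenylsilane
Product: 5 (2E)-5-{[tert-butyl(diphenyl)silyl]oxy}-3-methylpent-2-en-1-ol, via alkenyldimethylalane 3 (not isolated), via lithium alkenylaluminate 4 (not isolated)
Conditions: Me3Al, Cp2ZrCl2 (cat.), CH2Cl2, 0 °C to rt; evaporate; n-BuLi, THF/hexane, −78 to 0 °C; (CH2O)n, rt
Reagents that add atoms: trimethylaluminium, C[Al](C)C; formaldehyde (as paraformaldehyde), C=O
Why: Negishi zirconium-catalysed methylalumination adds CH3 and Al syn across the terminal alkyne with Al at the terminus, and hydroxymethylation of the derived aluminate proceeds with retention, so the E trisubstituted alkene is fixed.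

Step 3
Reactants: 5 (2E)-5-{[tert-butyl(diphenyl)silyl]oxy}-3-methylpent-2-en-1-ol
Product: 6 {[(3E)-5-bromo-3-methylpent-3-en-1-yl]oxy}(tert-butyl)diphenylsilane
Conditions: CBr4, PPh3, CH2Cl2, 0 °C
Reagents that add atoms: tetrabromomethane, BrC(Br)(Br)Br
Why: Appel bromination of the primary allylic alcohol under neutral conditions should give the bromide without allylic transposition and leaves the silyl ether intact.

Step 4
Reactants: 6 {[(3E)-5-bromo-3-methylpent-3-en-1-yl]oxy}(tert-butyl)diphenylsilane; 7 2-methylprop-2-en-1-ol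
Product: 9 (5E)-8-{[tert-butyl(diphenyl)silyl]oxy}-6-methyl-2-methylideneoct-5-en-1-ol, via dilithio dianion 8 (not isolated)
Conditions: 7 (excess), n-BuLi (2 equiv per 7), TMEDA, Et2O/hexane, 0 °C to rt; then 6, THF, −78 °C to rt
Reagents that add atoms: none
Why: Deprotonation of O–H and then alkoxide-directed allylic lithiation gives the 2-(lithiomethyl)allyl alkoxide, whose carbanion should displace the primary allylic bromide by SN2 alkylation, as is known for prenyl-type bromides.

Step 5
Reactants: 9 (5E)-8-{[tert-butyl(diphenyl)silyl]oxy}-6-methyl-2-methylideneoct-5-en-1-ol; 10 acrolein dimethyl acetal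
Product: 11 tert-butyl{[(3E)-7-{[(1-methoxyprop-2-en-1-yl)oxy]methyl}-3-methylocta-3,7-dien-1-yl]oxy}diphenylsilane
Conditions: 10 (large excess), PPTS (cat.), toluene, 5 Å molecular sieves, rt
Reagents that add atoms: none
Why: Acid-catalysed transacetalisation with excess 10 and removal of methanol should stop at the mixed acetal; the new acetal centre is uncontrolled and is destroyed in step 20.

Step 6
Reactants: 11 tert-butyl{[(3E)-7-{[(1-methoxyprop-2-en-1-yl)oxy]methyl}-3-methylocta-3,7-dien-1-yl]oxy}diphenylsilane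
Product: 12 (3E)-7-{[(1-methoxyprop-2-en-1-yl)oxy]methyl}-3-methylocta-3,7-dien-1-ol
Conditions: Bu4NF, THF, 0 °C to rt
Reagents that add atoms: none
Why: Fluoride-induced desilylation is basic, so the acid-labile acetal should be untouched.

Step 7
Reactants: 12 (3E)-7-{[(1-methoxyprop-2-en-1-yl)oxy]methyl}-3-methylocta-3,7-dien-1-ol
Product: 13 (3E)-7-{[(1-methoxyprop-2-en-1-yl)oxy]methyl}-3-methylocta-3,7-dienal
Conditions: Dess–Martin periodinane, pyridine, CH2Cl2, 0 °C; used at once
Reagents that add atoms: none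
Why: Pyridine-buffered Dess–Martin oxidation gives the β,γ-unsaturated aldehyde without acid or base strong enough to move the alkene into conjugation or cleave the acetal.

Step 8
Reactants: 14 pent-4-yn-1-ol
Product: 16 (4E)-5-iodo-4-methylpent-4-en-1-ol, via alkenylalane alkoxide 15 (not isolated)
Conditions: Me3Al, Cp2ZrCl2 (cat.), CH2Cl2, 0 °C to rt; then I2, THF, −30 to 0 °C
Reagents that add atoms: trimethylaluminium, C[Al](C)C; iodine, II
Why: Negishi zirconium-catalysed syn methylalumination with Al at the terminus, then iodinolysis of the C–Al bond with retention, should give the E iodoalkene.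

Step 9
Reactants: 16 (4E)-5-iodo-4-methylpent-4-en-1-ol
Product: 17 (4E)-5-iodo-4-methylpent-4-enal
Conditions: Dess–Martin periodinane, pyridine, CH2Cl2, 0 °C to rt
Reagents that add atoms: none
Why: Dess–Martin oxidation of the primary alcohol stops at the aldehyde and leaves the iodoalkene alone.

Step 10
Reactants: 17 (4E)-5-iodo-4-methylpent-4-enal; 18 isopropenylmagnesium bromide
Product: 19 (6E)-7-iodo-2,6-dimethylhepta-1,6-dien-3-ol (racemic)
Conditions: THF, −78 to 0 °C
Reagents that add atoms: none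
Why: Grignard 1,2-addition to the aldehyde at low temperature spares the iodoalkene; the new carbinol centre is racemic and is erased in step 11.

Step 11
Reactants: 19 (6E)-7-iodo-2,6-dimethylhepta-1,6-dien-3-ol; 20 triethyl orthoacetate
Product: 22 ethyl (4E,8E)-9-iodo-4,8-dimethylnona-4,8-dienoate, via ketene acetal 21 (not isolated)
Conditions: 20 (excess), EtCO2H (cat.), 140 °C, EtOH distilled off
Reagents that add atoms: none
Why: In the Johnson orthoester Claisen rearrangement the ketene acetal reacts through a chair transition state with the carbinol substituent equatorial, which should give the E trisubstituted alkene and removes the carbinol centre.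

Step 12
Reactants: 22 ethyl (4E,8E)-9-iodo-4,8-dimethylnona-4,8-dienoate
Product: 23 ethyl 3-{(2R,3R)-3-[(3E)-4-iodo-3-methylbut-3-en-1-yl]-2-methyloxiran-2-yl}propanoate
Conditions: Shi ketone from D-fructose (cat.), KHSO5 (as the triple salt 2KHSO5·KHSO4·K2SO4), K2CO3, Bu4NHSO4, MeCN/CH2(OMe)2/aqueous Na2B4O7 buffer, 0 °C
Reagents that add atoms: potassium peroxymonosulfate, [K+].[O-]S(=O)(=O)OO
Why: In the Shi asymmetric epoxidation the chiral dioxirane attacks the electron-rich C4=C5 alkene through a spiro transition state that should give the (R,R)-epoxide, as for other E trisubstituted alkenes, while the electron-poor iodoalkene is left.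

Step 13
Reactants: 23 ethyl 3-{(2R,3R)-3-[(3E)-4-iodo-3-methylbut-3-en-1-yl]-2-methyloxiran-2-yl}propanoate
Product: 24 (5S)-5-[(1R,4E)-1-hydroxy-5-iodo-4-methylpent-4-en-1-yl]-5-methyldihydrofuran-2(3H)-one
Conditions: camphorsulfonic acid (cat.), H2O (2 equiv), CH2Cl2, 0 °C to rt
Reagents that add atoms: water, O
Why: Acid-promoted lactonisation of the epoxy ester (5-exo attack of the carbonyl oxygen on the tertiary epoxide carbon, then hydrolysis of the dialkoxycarbenium ion) inverts the quaternary carbon and retains the secondary one, which should give the 5S,1′R hydroxy γ-lactone.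

Step 14
Reactants: 24 (5S)-5-[(1R,4E)-1-hydroxy-5-iodo-4-methylpent-4-en-1-yl]-5-methyldihydrofuran-2(3H)-one
Product: 25 (5S)-5-{(1R,4E)-5-iodo-4-methyl-1-[(triethylsilyl)oxy]pent-4-en-1-yl}-5-methyldihydrofuran-2(3H)-one
Conditions: Et3SiOTf, 2,6-lutidine, CH2Cl2, −78 to 0 °C
Reagents that add atoms: triethylsilyl trifluoromethanesulfonate, CC[Si](CC)(CC)OS(=O)(=O)C(F)(F)F
Why: Silylation with the silyl triflate caps the hindered secondary hydroxyl, so that only the carbinol made later is acetylated in step 18.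

Step 15
Reactants: 13 (3E)-7-{[(1-methoxyprop-2-en-1-yl)oxy]methyl}-3-methylocta-3,7-dienal; 25 (5S)-5-{(1R,4E)-5-iodo-4-methyl-1-[(triethylsilyl)oxy]pent-4-en-1-yl}-5-methyldihydrofuran-2(3H)-one
Product: 26 (5S)-5-[(1R,4E,8E)-6-hydroxy-12-{[(1-methoxyprop-2-en-1-yl)oxy]methyl}-4,8-dimethyl-1-[(triethylsilyl)oxy]trideca-4,8,12-trien-1-yl]-5-methyldihydrofuran-2(3H)-one (both C6 epimers)
Conditions: CrCl2 (excess), NiCl2 (cat.), degassed DMSO, rt
Reagents that add atoms: none
Why: In the Nozaki–Hiyama–Kishi coupling the iodoalkene adds to zerovalent nickel, is passed to chromium with retention of the E geometry and adds only to the aldehyde, tolerating lactone, acetal and silyl ether; the C6 carbinol is uncontrolled here and is set in steps 16 and 17.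

Step 16
Reactants: 26 (5S)-5-[(1R,4E,8E)-6-hydroxy-12-{[(1-methoxyprop-2-en-1-yl)oxy]methyl}-4,8-dimethyl-1-[(triethylsilyl)oxy]trideca-4,8,12-trien-1-yl]-5-methyldihydrofuran-2(3H)-one
Product: 27 (5S)-5-[(1R,4E,8E)-12-{[(1-methoxyprop-2-en-1-yl)oxy]methyl}-4,8-dimethyl-6-oxo-1-[(triethylsilyl)oxy]trideca-4,8,12-trien-1-yl]-5-methyldihydrofuran-2(3H)-one
Conditions: Dess–Martin periodinane, pyridine, CH2Cl2, 0 °C
Reagents that add atoms: none
Why: Buffered Dess–Martin oxidation of the allylic alcohol merges both C6 epimers into one enone under conditions that should not move the skipped C8 alkene into conjugation.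

Step 17
Reactants: 27 (5S)-5-[(1R,4E,8E)-12-{[(1-methoxyprop-2-en-1-yl)oxy]methyl}-4,8-dimethyl-6-oxo-1-[(triethylsilyl)oxy]trideca-4,8,12-trien-1-yl]-5-methyldihydrofuran-2(3H)-one
Product: 28 (5S)-5-[(1R,4E,6S,8E)-6-hydroxy-12-{[(1-methoxyprop-2-en-1-yl)oxy]methyl}-4,8-dimethyl-1-[(triethylsilyl)oxy]trideca-4,8,12-trien-1-yl]-5-methyldihydrofuran-2(3H)-one
Conditions: (R)-2-methyl-CBS-oxazaborolidine, catecholborane, toluene, −78 °C
Reagents that add atoms: none
Why: In the Corey–Bakshi–Shibata reduction the (R)-oxazaborolidine binds the ketone with the alkenyl group as the large substituent and directs hydride to the face that should give the 6S alcohol, the sense known for alkenyl alkyl ketones, while catecholborane at low temperature spares alkenes and lactone.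

Step 18
Reactants: 28 (5S)-5-[(1R,4E,6S,8E)-6-hydroxy-12-{[(1-methoxyprop-2-en-1-yl)oxy]methyl}-4,8-dimethyl-1-[(triethylsilyl)oxy]trideca-4,8,12-trien-1-yl]-5-methyldihydrofuran-2(3H)-one
Product: 29 (5S)-5-[(1R,4E,6S,8E)-6-(acetyloxy)-12-{[(1-methoxyprop-2-en-1-yl)oxy]methyl}-4,8-dimethyl-1-[(triethylsilyl)oxy]trideca-4,8,12-trien-1-yl]-5-methyldihydrofuran-2(3H)-one
Conditions: Ac2O, pyridine, DMAP (cat.), CH2Cl2, 0 °C to rt
Reagents that add atoms: acetic anhydride, CC(=O)OC(C)=O
Why: DMAP-catalysed acetylation of the only free hydroxyl takes place at oxygen, so C6 keeps its configuration.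

Step 19
Reactants: 29 (5S)-5-[(1R,4E,6S,8E)-6-(acetyloxy)-12-{[(1-methoxyprop-2-en-1-yl)oxy]methyl}-4,8-dimethyl-1-[(triethylsilyl)oxy]trideca-4,8,12-trien-1-yl]-5-methyldihydrofuran-2(3H)-one
Product: 30 (5S)-5-[(1R,4E,6S,8E)-6-(acetyloxy)-1-hydroxy-12-{[(1-methoxyprop-2-en-1-yl)oxy]methyl}-4,8-dimethyltrideca-4,8,12-trien-1-yl]-5-methyldihydrofuran-2(3H)-one
Conditions: Bu4NF/AcOH (1:1), THF, 0 °C to rt
Reagents that add atoms: none
Why: Acetic-acid-buffered fluoride desilylation should free the secondary hydroxyl without touching the allylic acetate, the lactone or the acetal.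

Step 20
Reactants: 30 (5S)-5-[(1R,4E,6S,8E)-6-(acetyloxy)-1-hydroxy-12-{[(1-methoxyprop-2-en-1-yl)oxy]methyl}-4,8-dimethyltrideca-4,8,12-trien-1-yl]-5-methyldihydrofuran-2(3H)-one
Product: 32 10-acetylirciformonin B, via methoxydihydrofuran 31 (not isolated)
Conditions: second-generation Hoveyda–Grubbs catalyst (cat.), CH2Cl2, high dilution, 40 °C; then PPTS (cat.), rt
Reagents that add atoms: none
Why: Initiation is expected at the unhindered CH=CH2 of the acetal; the ruthenium carbene then engages the methylidene group of the allyl ether in a [2+2] cycloaddition and cycloreversion, ethene leaves, and the new C3=C4 bond completes 2-methoxy-2,5-dihydrofuran 31. The closest known reaction type is ring-closing metathesis of allyl ethers of acrolein-derived mixed acetals followed by acid aromatisation to furans. The five-membered ring is closed by intramolecular alkene metathesis with both alkene carbons ending inside the ring. The pyridinium acid then ionises the acetal to an oxocarbenium ion, a proton is lost from the ring CH2, and the gain of aromaticity makes the loss of methanol irreversible. No stereocentre is formed and the acetal centre disappears, so both acetal epimers converge. Only chemoselectivity is needed: the trisubstituted C4′ and C8′ alkenes are slower partners that could close only strained or medium rings, and the free hydroxyl, lactone and allylic acetate tolerate the catalyst and the weak acid.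

Compound list
1 | but-3-yn-1-ol | C#CCCO | starting material
2 | tert-butyl(but-3-yn-1-yloxy)diphenylsilane | C#CCCO[Si](c1ccccc1)(c1ccccc1)C(C)(C)C | intermediate
3 | [(1E)-4-{[tert-butyl(diphenyl)silyl]oxy}-2-methylbut-1-en-1-yl]dimethylalane | C[Al](C)/C=C(C)/CCO[Si](c1ccccc1)(c1ccccc1)C(C)(C)C | intermediate
4 | lithium butyl[(1E)-4-{[tert-butyl(diphenyl)silyl]oxy}-2-methylbut-1-en-1-yl]dimethylaluminate | [Li+].CCCC[Al-](C)(C)/C=C(C)/CCO[Si](c1ccccc1)(c1ccccc1)C(C)(C)C | intermediate
5 | (2E)-5-{[tert-butyl(diphenyl)silyl]oxy}-3-methylpent-2-en-1-ol | OC/C=C(C)/CCO[Si](c1ccccc1)(c1ccccc1)C(C)(C)C | intermediate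
6 | {[(3E)-5-bromo-3-methylpent-3-en-1-yl]oxy}(tert-butyl)diphenylsilane | BrC/C=C(C)/CCO[Si](c1ccccc1)(c1ccccc1)C(C)(C)C | intermediate
7 | 2-methylprop-2-en-1-ol | C=C(C)CO | starting material
8 | lithium 2-(lithiomethyl)prop-2-en-1-olate | [Li]CC(=C)CO[Li] | intermediate
9 | (5E)-8-{[tert-butyl(diphenyl)silyl]oxy}-6-methyl-2-methylideneoct-5-en-1-ol | C=C(CO)CC/C=C(C)/CCO[Si](c1ccccc1)(c1ccccc1)C(C)(C)C | intermediate
10 | acrolein dimethyl acetal (3,3-dimethoxyprop-1-ene) | C=CC(OC)OC | starting material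
11 | tert-butyl{[(3E)-7-{[(1-methoxyprop-2-en-1-yl)oxy]methyl}-3-methylocta-3,7-dien-1-yl]oxy}diphenylsilane | C=CC(OC)OCC(=C)CC/C=C(C)/CCO[Si](c1ccccc1)(c1ccccc1)C(C)(C)C | intermediate
12 | (3E)-7-{[(1-methoxyprop-2-en-1-yl)oxy]methyl}-3-methylocta-3,7-dien-1-ol | C=CC(OC)OCC(=C)CC/C=C(C)/CCO | intermediate
13 | (3E)-7-{[(1-methoxyprop-2-en-1-yl)oxy]methyl}-3-methylocta-3,7-dienal | C=CC(OC)OCC(=C)CC/C=C(C)/CC=O | intermediate
14 | pent-4-yn-1-ol | C#CCCCO | starting material
15 | dimethylaluminium (4E)-5-(dimethylalumanyl)-4-methylpent-4-en-1-olate | C[Al](C)/C=C(C)/CCCO[Al](C)C | intermediate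
16 | (4E)-5-iodo-4-methylpent-4-en-1-ol | OCCC/C(C)=C/I | intermediate
17 | (4E)-5-iodo-4-methylpent-4-enal | O=CCC/C(C)=C/I | intermediate
18 | isopropenylmagnesium bromide | C=C(C)[Mg]Br | starting material
19 | (6E)-7-iodo-2,6-dimethylhepta-1,6-dien-3-ol (racemic) | C=C(C)C(O)CC/C(C)=C/I | intermediate
20 | triethyl orthoacetate (1,1,1-triethoxyethane) | CC(OCC)(OCC)OCC | starting material
21 | (1E)-5-[(1-ethoxyethenyl)oxy]-1-iodo-2,6-dimethylhepta-1,6-diene | C=C(OCC)OC(CC/C(C)=C/I)C(C)=C | intermediate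
22 | ethyl (4E,8E)-9-iodo-4,8-dimethylnona-4,8-dienoate | CCOC(=O)CC/C(C)=C/CC/C(C)=C/I | intermediate
23 | ethyl 3-{(2R,3R)-3-[(3E)-4-iodo-3-methylbut-3-en-1-yl]-2-methyloxiran-2-yl}propanoate | CCOC(=O)CC[C@@]1(C)O[C@@H]1CC/C(C)=C/I | intermediate
24 | (5S)-5-[(1R,4E)-1-hydroxy-5-iodo-4-methylpent-4-en-1-yl]-5-methyldihydrofuran-2(3H)-one | I/C=C(C)/CC[C@@H](O)[C@]1(C)CCC(=O)O1 | intermediate
25 | (5S)-5-{(1R,4E)-5-iodo-4-methyl-1-[(triethylsilyl)oxy]pent-4-en-1-yl}-5-methyldihydrofuran-2(3H)-one | I/C=C(C)/CC[C@@H](O[Si](CC)(CC)CC)[C@]1(C)CCC(=O)O1 | intermediate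
26 | (5S)-5-[(1R,4E,8E)-6-hydroxy-12-{[(1-methoxyprop-2-en-1-yl)oxy]methyl}-4,8-dimethyl-1-[(triethylsilyl)oxy]trideca-4,8,12-trien-1-yl]-5-methyldihydrofuran-2(3H)-one (both C6 epimers) | C=CC(OC)OCC(=C)CC/C=C(C)/CC(O)/C=C(C)/CC[C@@H](O[Si](CC)(CC)CC)[C@]1(C)CCC(=O)O1 | intermediate
27 | (5S)-5-[(1R,4E,8E)-12-{[(1-methoxyprop-2-en-1-yl)oxy]methyl}-4,8-dimethyl-6-oxo-1-[(triethylsilyl)oxy]trideca-4,8,12-trien-1-yl]-5-methyldihydrofuran-2(3H)-one | C=CC(OC)OCC(=C)CC/C=C(C)/CC(=O)/C=C(C)/CC[C@@H](O[Si](CC)(CC)CC)[C@]1(C)CCC(=O)O1 | intermediate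
28 | (5S)-5-[(1R,4E,6S,8E)-6-hydroxy-12-{[(1-methoxyprop-2-en-1-yl)oxy]methyl}-4,8-dimethyl-1-[(triethylsilyl)oxy]trideca-4,8,12-trien-1-yl]-5-methyldihydrofuran-2(3H)-one | C=CC(OC)OCC(=C)CC/C=C(C)/C[C@H](O)/C=C(C)/CC[C@@H](O[Si](CC)(CC)CC)[C@]1(C)CCC(=O)O1 | intermediate
29 | (5S)-5-[(1R,4E,6S,8E)-6-(acetyloxy)-12-{[(1-methoxyprop-2-en-1-yl)oxy]methyl}-4,8-dimethyl-1-[(triethylsilyl)oxy]trideca-4,8,12-trien-1-yl]-5-methyldihydrofuran-2(3H)-one | C=CC(OC)OCC(=C)CC/C=C(C)/C[C@H](OC(C)=O)/C=C(C)/CC[C@@H](O[Si](CC)(CC)CC)[C@]1(C)CCC(=O)O1 | intermediate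
30 | (5S)-5-[(1R,4E,6S,8E)-6-(acetyloxy)-1-hydroxy-12-{[(1-methoxyprop-2-en-1-yl)oxy]methyl}-4,8-dimethyltrideca-4,8,12-trien-1-yl]-5-methyldihydrofuran-2(3H)-one (both acetal epimers) | C=CC(OC)OCC(=C)CC/C=C(C)/C[C@H](OC(C)=O)/C=C(C)/CC[C@@H](O)[C@]1(C)CCC(=O)O1 | intermediate
31 | (5S)-5-[(1R,4E,6S,8E)-6-(acetyloxy)-1-hydroxy-11-(5-methoxy-2,5-dihydrofuran-3-yl)-4,8-dimethylundeca-4,8-dien-1-yl]-5-methyldihydrofuran-2(3H)-one | COC1C=C(CC/C=C(C)/C[C@H](OC(C)=O)/C=C(C)/CC[C@@H](O)[C@]2(C)CCC(=O)O2)CO1 | intermediate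
32 | 10-acetylirciformonin B, (5S)-5-[(1R,4E,6S,8E)-6-(acetyloxy)-11-(furan-3-yl)-1-hydroxy-4,8-dimethylundeca-4,8-dien-1-yl]-5-methyldihydrofuran-2(3H)-one | CC(=O)O[C@H](/C=C(\C)CC[C@@H](O)[C@]1(C)CCC(=O)O1)C/C(C)=C/CCc1ccoc1 | target

Total step count: 20. Longest linear sequence: 13 steps (steps 1–7, then 15–20; the east branch, steps 8–14 then 15–20, is equally long).

Steps most likely to fail

Step 20. The catalyst may decay before it closes onto the hindered methylidene group, so that alkene isomerisation or intermolecular metathesis takes over, or the acid stage may ionise the allylic acetate. The fallback moves the ring closure to the west fragment, where neither acetate nor lactone is present, and carries the furan through the union, which uses no reagent that attacks a furan. It sets out from 11: the same ruthenium catalyst and then PPTS should give tert-butyl{[(3E)-6-(furan-3-yl)-3-methylhex-3-en-1-yl]oxy}diphenylsilane F1. Bu4NF then gives (3E)-6-(furan-3-yl)-3-methylhex-3-en-1-ol F2, and buffered Dess–Martin oxidation gives (3E)-6-(furan-3-yl)-3-methylhex-3-enal F3. CrCl2/NiCl2 coupling with 25 gives (5S)-5-[(1R,4E,8E)-11-(furan-3-yl)-6-hydroxy-4,8-dimethyl-1-[(triethylsilyl)oxy]undeca-4,8-dien-1-yl]-5-methyldihydrofuran-2(3H)-one F4 as both C6 epimers. Oxidation gives the corresponding 6-oxo compound F5, reduction with the (R)-oxazaborolidine and catecholborane gives the (6S)-alcohol F6, and acetylation gives the O-triethylsilyl ether of the target F7. Buffered Bu4NF comes back to the route at 32.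

Step 17. Hydride delivery may show poor facial selectivity because the two ketone substituents are of similar size, and the C8 alkene of the skipped dienone may drift into conjugation. The fallback avoids the ketone altogether: it sets out from 13 and 25 and joins them with CrCl2 and catalytic NiCl2 in the presence of a stoichiometric chiral oxazoline sulfonamide ligand on chromium, the enantiomer of the ligand being chosen to favour the 6S carbinol. It comes back to the route at 28 and makes no new compound.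

Step 4. C-lithiation of 7 may be incomplete, and O-alkylation or elimination of the bromide may compete. The fallback builds the same bond pattern by an sp3–sp2 cross-coupling. It sets out from 2: methylalumination and aluminate formation as in step 2 (through 3 and 4), then oxirane in place of formaldehyde, should give (3E)-6-{[tert-butyl(diphenyl)silyl]oxy}-4-methylhex-3-en-1-ol F8. I2, PPh3 and imidazole give tert-butyl{[(3E)-6-iodo-3-methylhex-3-en-1-yl]oxy}diphenylsilane F9. t-BuLi in Et2O at −78 °C and then 9-methoxy-9-borabicyclo[3.3.1]nonane give the lithium B-alkyl-B-methoxyborate F10. Suzuki–Miyaura coupling of F10 with commercial 2-bromoprop-2-en-1-ol (Pd(dppf)Cl2, AsPh3, aqueous Cs2CO3, DMF) comes back to the route at 9.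

Further compounds
F1 | step 20 | tert-butyl{[(3E)-6-(furan-3-yl)-3-methylhex-3-en-1-yl]oxy}diphenylsilane | CC(C)(C)[Si](OCC/C(C)=C/CCc1ccoc1)(c1ccccc1)c1ccccc1
F2 | step 20 | (3E)-6-(furan-3-yl)-3-methylhex-3-en-1-ol | OCC/C(C)=C/CCc1ccoc1
F3 | step 20 | (3E)-6-(furan-3-yl)-3-methylhex-3-enal | O=CC/C(C)=C/CCc1ccoc1
F4 | step 20 | (5S)-5-[(1R,4E,8E)-11-(furan-3-yl)-6-hydroxy-4,8-dimethyl-1-[(triethylsilyl)oxy]undeca-4,8-dien-1-yl]-5-methyldihydrofuran-2(3H)-one (both C6 epimers) | OC(/C=C(\C)CC[C@@H](O[Si](CC)(CC)CC)[C@]1(C)CCC(=O)O1)C/C(C)=C/CCc1ccoc1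
F5 | step 20 | (5S)-5-[(1R,4E,8E)-11-(furan-3-yl)-4,8-dimethyl-6-oxo-1-[(triethylsilyl)oxy]undeca-4,8-dien-1-yl]-5-methyldihydrofuran-2(3H)-one | O=C(/C=C(\C)CC[C@@H](O[Si](CC)(CC)CC)[C@]1(C)CCC(=O)O1)C/C(C)=C/CCc1ccoc1
F6 | step 20 | (5S)-5-[(1R,4E,6S,8E)-11-(furan-3-yl)-6-hydroxy-4,8-dimethyl-1-[(triethylsilyl)oxy]undeca-4,8-dien-1-yl]-5-methyldihydrofuran-2(3H)-one | O[C@H](/C=C(\C)CC[C@@H](O[Si](CC)(CC)CC)[C@]1(C)CCC(=O)O1)C/C(C)=C/CCc1ccoc1
F7 | step 20 | (5S)-5-[(1R,4E,6S,8E)-6-(acetyloxy)-11-(furan-3-yl)-4,8-dimethyl-1-[(triethylsilyl)oxy]undeca-4,8-dien-1-yl]-5-methyldihydrofuran-2(3H)-one | CC(=O)O[C@H](/C=C(\C)CC[C@@H](O[Si](CC)(CC)CC)[C@]1(C)CCC(=O)O1)C/C(C)=C/CCc1ccoc1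
F0 | step 17 | none | none
F8 | step 4 | (3E)-6-{[tert-butyl(diphenyl)silyl]oxy}-4-methylhex-3-en-1-ol | OCC/C=C(C)/CCO[Si](c1ccccc1)(c1ccccc1)C(C)(C)C
F9 | step 4 | tert-butyl{[(3E)-6-iodo-3-methylhex-3-en-1-yl]oxy}diphenylsilane | ICC/C=C(C)/CCO[Si](c1ccccc1)(c1ccccc1)C(C)(C)C
F10 | step 4 | lithium 9-[(3E)-6-{[tert-butyl(diphenyl)silyl]oxy}-4-methylhex-3-en-1-yl]-9-methoxy-9-boranuidabicyclo[3.3.1]nonane | [Li+].CO[B-]1(CC/C=C(C)/CCO[Si](c2ccccc2)(c2ccccc2)C(C)(C)C)C2CCCC1CCC2
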